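## Structural features

The target 22 is a 7-alkoxycoumarin. The phenol oxygen carries a five-carbon chain (C11 on oxygen, then C10, C9, C8, C7) that ends on the methine C6 of a cyclohexanone numbered C1 (gem-dimethyl), C2 (ketone), C3, C4, C5 (tertiary methyl carbinol) and C6. C5 (S) and C6 (S) are directly bonded with the hydroxyl trans to the C7 arm, so the C5 methyl is cis to the arm and, with the arm equatorial, axial and syn to the axial methyl on C1. C9 (R), the second methyl carbinol, lies two methylene groups away from C6 and is beyond reliable induction from the ring. The coumarin lactone does not tolerate hydrides, organometallic reagents or hot hydroxide, the two tertiary alcohols dehydrate under acid, and a C2 ketone would not survive the reductions needed on the chain. The C5 hydroxyl stands 1,4 to C8, so a leaving group on C8 invites closure of a tetrahydrofuran. The real difficulty is the congested C5–C6 bond, which joins a fully substituted carbinol carbon to a methine flanked by the quaternary C1, with both configurations fixed. The key step exploits the 1,4-relationship between the C5 oxygen and a carboxyl-level C8 (a γ-hydroxy ester across C5–C6–C7–C8): natural carbonyl polarity cannot assemble it, but a C5 ketyl adding to C6 as the β-carbon of an enoate forms it and closes the C1–C6 ring in the same event.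

## Logic of the disconnections

**22 ⇒ 21.** No skeletal bond is cut; the C2 carbonyl is traced back to a C2 carbinol. A ketone at C2 would not survive the hydride and organometallic steps on the chain, and a C2–O stereocentre is wanted as the control element of the ring closure. The demand is an oxidant that touches only the single secondary alcohol of 21.

**21 ⇒ 19 + 20.** The C11–O(aryl) bond is cut. The lactone of 20 is the most fragile unit, so it is attached after every hydride, organometallic and fluoride step. The gain is convergence: the whole carbon skeleton becomes the tetraol 19. The demand is activation of the one primary hydroxyl of 19 among four hydroxyls.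

**19 ⇒ 18.** The two O–Si bonds at C2 and C5 are cut. Desilylation is placed before the coupling with 20 so that the forcing fluoride conditions needed at the neopentyl C2 ether meet no lactone.

**18 ⇒ 17 ⇒ 16.** The C10–H bond and then the epoxide C–O bonds at C9 and C10 are cut. C9 is too remote for substrate control, so its configuration is reduced to the geometry of a C9=C10 olefin plus a reagent-controlled epoxidation. The demands are a geometrically pure E-allylic alcohol and hydride delivery to C10 only.

**16 ⇒ 14.** The C9–CH3 and C10–C11 bonds are cut, leaving a terminal alkyne. A syn methylmetalation followed by a one-carbon electrophile fixes the trisubstituted olefin geometry by mechanism. The demand is methyl transfer to the internal carbon C9.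

**14 ⇒ 13 ⇒ 12 ⇒ 11.** The C8–C9 bond is cut (acetylide plus primary iodide), and C8 is traced back through the alcohol to the ester. A C8 electrophile is only safe once the C5 oxygen is capped, which is why 11 and not 10 enters this sequence.

**11 ⇒ 10.** The O–Si bond at C5 is cut. The demand is silylation of a hindered tertiary alcohol.

**10 ⇒ 9.** The C5–C6 bond is cut, opening the ring. This is the polarity-reversed step: it removes the ring and both ring stereocentres and leaves an acyclic keto enoate with one stereocentre. The demand is a chair transition state governed by the C2 silyloxy group, with ring closure faster than simple reduction.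

**9 ⇒ 8.** The C6=C7 bond is cut. The demand is olefination of the aldehyde in the presence of the methyl ketone, with E geometry and no enolate formation.

**8 ⇒ 6.** Both C=O bonds are traced back to C=CH2 groups. One oxidative cleavage reveals the C5 ketone and the C6 aldehyde together, so the ketone never needs a protecting group.

**6 ⇒ 5 ⇒ 1 + 2.** The O–Si bond and then the C1–C2 bond are cut. A reverse prenyl transfer installs the gem-dimethyl carbon, a vinyl group as the latent C6 aldehyde, and the C2 stereocentre. The demand is enantioface control by a chiral borane and transfer through the γ-carbon.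

## Other disconnections considered

**Alternative 1:** The cut is at the two ring C–O bonds (C2=O and C5–O); no C–C bond is made and the ring comes preassembled in the cyclohexadiene A1.
- Forward step: singlet oxygen adds across C2 and C5 of A1, and triethylamine fragments the endoperoxide by removing the C2 hydrogen, giving the hydroxy enone A2.
- In favour: oxygen should approach anti to the C6 side chain, so the trans relationship of C5–O and the arm follows from a concerted cycloaddition. On C5/C6 relative control this is at least the equal of the chosen plan and probably the better. C2 arrives as the ketone with no masking stereocentre and no final oxidation, which is also better.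
- Against: the absolute configuration at C6 must already be in A1, and the regiodefined diene has to be prepared. Ene reactions of singlet oxygen at the allylic positions can compete. A2 still needs alkene reduction, and its chain stops at a masked C9 methyl ketone. C10, C11 and the C9 carbinol then require the same olefination/epoxidation/hydride sequence, now in the presence of a C2 ketone and a free C5 hydroxyl that need protection.
- Comparison: pericyclic instead of radical, and shorter for the ring but longer and more protection-heavy for the chain, so overall length is about equal. The chosen plan derives C5 and C6 from one reagent-set centre and keeps C2 masked through the hydride steps.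

**Alternative 2:** The cut is at C9–C10 (with the ester C–O on the C5 oxygen).
- Forward step: SmI2 converts the bromoacetate A3 into a samarium enolate that adds to the C9 ketone and closes the eight-membered hydroxy lactone A4.
- In favour: C10 and C11 arrive as one unit, and C9 is set by relay from C5 without an external chiral reagent. One hydride reduction of A4 would free C5–OH, C9–OH and C11–OH together. For the chain this is better in step economy than the chosen alkyne/epoxidation sequence, and the acyl group also solves the C5 hydroxyl problem.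
- Against: acylating the hindered tertiary C5 hydroxyl is difficult. Closing a medium ring competes with plain reduction of the carbon–bromine bond. The sense and level of 1,5-induction through a flexible eight-membered transition state are hard to predict. The β-hydroxy lactone can undergo retro-aldol cleavage on the Lewis acidic trivalent samarium.
- Comparison: A3 still needs the ring with C5 and C6 in place, so this plan complements the ring-forming step and does not replace it. The chosen plan pays more steps for a C9 configuration that rests on a well-calibrated reagent rule.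

**Alternative 3:** The cuts are at C6–C7 and C1–CH3; no ring is formed and the ring comes from the silyl quinol ether A5.
- Forward step: the Grignard reagent A6, with CuBr·SMe2 and a chiral ferrocenyl diphosphine, adds to one enone arm of A5 and the enolate is trapped with iodomethane to give A7.
- In favour: this is the most convergent plan. The whole chain with C9 already configured arrives in one C–C bond formation, the step is catalytic and asymmetric, and C5 is oxygenated from the start. In step economy it is clearly the better plan.
- Against: the catalyst must choose between enantiotopic arms while the nucleophile must enter anti to the silyloxy group and syn to the methyl at C5, two groups of similar size. Alkylation of a magnesium enolate is sluggish, and a second methylation is needed to make C1 quaternary next to the new C6 centre. The 4-silyloxy enone can aromatise by loss of silanol. A6 needs its own asymmetric synthesis and is a β-silyloxy organomagnesium.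
- Comparison: polar organocopper addition to a preformed ring instead of radical ring closure. It is better on length and weaker on predictability of the C5/C6 relationship, which the chosen plan derives from a chair transition state with a single anchor.

Key step: step 5

Assumption: the prenylborane of step 1 is taken to follow the facial preference of the parent allylborane of the same pinene series (Re-face attack for the (−)-α-pinene series; otherwise the reagent from (+)-α-pinene would be used), and 4-methylpent-4-enal is treated as a purchasable aldehyde.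

Abbreviations: TBS = tert-butyldimethylsilyl, TES = triethylsilyl, TBSO/TESO = the corresponding silyloxy groups, Ipc = isopinocampheyl.

## Route

Step 1
Reactants: 1 4-methylpent-4-enal; 2 3-methylbuta-1,2-diene
Product: 5 (4S)-3,3,7-trimethylocta-1,7-dien-4-ol, via prenylbis(isopinocampheyl)borane 3 (not isolated), via diisopinocampheylborinate ester 4 (not isolated)
Conditions: (+)-Ipc2BH [from (−)-α-pinene], 2, THF, −25 °C; then 1, −78 °C → rt; NaOH, H2O2, H2O, 0 °C → rt
Reagents that add atoms: none
Why: Brown-type asymmetric allylboration: hydroboration of the allene gives the prenylborane, which transfers its γ-carbon (reverse prenylation) through a six-membered chair transition state. The Ipc groups of the (−)-α-pinene series direct attack to the Re face of the aldehyde, which sets C2 as (S); the isopropenyl group of 1 is inert to the allylborane.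

Step 2
Reactants: 5 (4S)-3,3,7-trimethylocta-1,7-dien-4-ol
Product: 6 tert-butyl(dimethyl){[(4S)-3,3,7-trimethylocta-1,7-dien-4-yl]oxy}silane
Conditions: TBSOTf, 2,6-lutidine, CH2Cl2, −78 → 0 °C
Reagents that add atoms: tert-butyldimethylsilyl triflate, CC(C)(C)[Si](C)(C)OS(=O)(=O)C(F)(F)F
Why: Silyl triflate silylation of a neopentyl secondary alcohol; the robust TBS ether masks C2–O through all later reductive and organometallic steps and serves as the equatorial anchor of the ring closure.

Step 3
Reactants: 6 tert-butyl(dimethyl){[(4S)-3,3,7-trimethylocta-1,7-dien-4-yl]oxy}silane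
Product: 8 (3S)-3-(TBSO)-2,2-dimethyl-6-oxoheptanal, via bis-ozonide 7 (not isolated)
Conditions: O3, CH2Cl2, −78 °C; then PPh3, −78 °C → rt
Reagents that add atoms: ozone, O=[O+][O-]
Why: Ozonolysis with reductive work-up cleaves both terminal alkenes in one operation, the 1,1-disubstituted one to the C5 methyl ketone and the vinyl group to the C6 aldehyde, so no ketone protecting group is needed. The aldehyde has no α-hydrogen and cannot eliminate the β-silyloxy group.

Step 4
Reactants: 8 (3S)-3-(TBSO)-2,2-dimethyl-6-oxoheptanal
Product: 9 methyl (2E,5S)-5-(TBSO)-4,4-dimethyl-8-oxonon-2-enoate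
Conditions: Ph3P=CHCO2Me, toluene, 80 °C
Reagents that add atoms: methyl (triphenylphosphoranylidene)acetate, COC(=O)C=P(c1ccccc1)(c1ccccc1)c1ccccc1
Why: Wittig olefination with a stabilised ylide under neutral conditions: the aldehyde reacts and the methyl ketone does not, no enolate is formed (no intramolecular aldol), and the stabilised ylide with an α-quaternary aldehyde should give the E-enoate.

Step 5
Reactants: 9 methyl (2E,5S)-5-(TBSO)-4,4-dimethyl-8-oxonon-2-enoate
Product: 10 methyl 2-[(1S,3S,6S)-3-(TBSO)-6-hydroxy-2,2,6-trimethylcyclohexyl]acetate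
Conditions: SmI2 (2.5 equiv), HMPA, t-BuOH (2 equiv), THF, −78 → 0 °C
Reagents that add atoms: none
Why: SmI2 (divalent samarium) with HMPA transfers one electron to the C5 methyl ketone; the samarium ketyl adds to C6, the β-carbon of the E-enoate, in a 6-exo-trig closure of the C1–C6 cyclohexane, and the ester-stabilised radical at C7 is reduced by a second SmI2 to the samarium enolate and protonated by t-BuOH. The closest known reaction type is the SmI2-mediated ketyl–olefin cyclisation of ketones tethered to α,β-unsaturated esters. C6 is controlled by the chair transition state in which the C2 silyloxy group and the enoate arm are both equatorial (cis-1,3), so the (S) centre from step 1 fixes the absolute sense. C5 is controlled by the ketyl oxygen: with its HMPA-solvated samarium it is the bulkiest group on C5 and takes the pseudo-equatorial site, which leaves the methyl axial and gives the hydroxyl trans to the acetate arm. HMPA also saturates the samarium and so suppresses a ketyl–ester chelate that would lead to the cis isomer and its lactone. The step needs ring closure to outrun simple reduction of ketone or enoate, and it needs 1,3- and 1,2-diastereocontrol. The gem-dimethyl group at C1 (Thorpe–Ingold compression, and no γ-hydrogen through which the enoate could deconjugate), the E geometry and the single equatorial anchor at C2 are the substrate features that secure this.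

Step 6
Reactants: 10 methyl 2-[(1S,3S,6S)-3-(TBSO)-6-hydroxy-2,2,6-trimethylcyclohexyl]acetate
Product: 11 methyl 2-[(1S,3S,6S)-3-(TBSO)-2,2,6-trimethyl-6-(TESO)cyclohexyl]acetate
Conditions: TESOTf, 2,6-lutidine, CH2Cl2, 0 °C → rt
Reagents that add atoms: triethylsilyl triflate, CC[Si](CC)(CC)OS(=O)(=O)C(F)(F)F
Why: Silyl triflate silylation of the hindered tertiary alcohol. Capping C5–O is required because a free C5 hydroxyl would close a tetrahydrofuran onto C8 (5-exo-tet) once C8 carries a leaving group; it also blocks lactonisation.

Step 7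
Reactants: 11 methyl 2-[(1S,3S,6S)-3-(TBSO)-2,2,6-trimethyl-6-(TESO)cyclohexyl]acetate
Product: 12 2-[(1S,3S,6S)-3-(TBSO)-2,2,6-trimethyl-6-(TESO)cyclohexyl]ethan-1-ol
Conditions: LiAlH4, Et2O, 0 °C
Reagents that add atoms: none
Why: Hydride reduction of the methyl ester to the primary alcohol; both silyl ethers are stable to LiAlH4.

Step 8
Reactants: 12 2-[(1S,3S,6S)-3-(TBSO)-2,2,6-trimethyl-6-(TESO)cyclohexyl]ethan-1-ol
Product: 13 1-iodo-2-[(1S,3S,6S)-3-(TBSO)-2,2,6-trimethyl-6-(TESO)cyclohexyl]ethane
Conditions: I2, PPh3, imidazole, CH2Cl2, 0 °C → rt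
Reagents that add atoms: iodine, [I][I]
Why: Appel-type iodination of the only free hydroxyl by SN2 displacement of the alkoxyphosphonium at a CH2 group; the buffered neutral medium keeps both silyl ethers.

Step 9
Reactants: 13 1-iodo-2-[(1S,3S,6S)-3-(TBSO)-2,2,6-trimethyl-6-(TESO)cyclohexyl]ethane
Product: 14 4-[(1S,3S,6S)-3-(TBSO)-2,2,6-trimethyl-6-(TESO)cyclohexyl]but-1-yne
Conditions: LiC≡CH·H2NCH2CH2NH2, DMSO/THF, 0 °C → rt
Reagents that add atoms: lithium acetylide–ethylenediamine complex, [Li+].[C-]#C.NCCN
Why: SN2 alkylation of lithium acetylide by a primary iodide without β-branching in a dipolar aprotic solvent forms C8–C9 and delivers the terminal alkyne; elimination should be minor.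

Step 10
Reactants: 14 4-[(1S,3S,6S)-3-(TBSO)-2,2,6-trimethyl-6-(TESO)cyclohexyl]but-1-yne
Product: 16 (2E)-3-methyl-5-[(1S,3S,6S)-3-(TBSO)-2,2,6-trimethyl-6-(TESO)cyclohexyl]pent-2-en-1-ol, via alkenyl(dimethyl)alane 15 (not isolated)
Conditions: Me3Al, Cp2ZrCl2 (cat.), CH2Cl2, 0 °C → rt; then n-BuLi, THF, −78 °C; (CH2O)n, −78 °C → rt
Reagents that add atoms: trimethylaluminium, C[Al](C)C; paraformaldehyde (as formaldehyde), C=O
Why: Negishi zirconium-catalysed methylalumination adds CH3 and Al syn across the alkyne with the methyl on the internal carbon C9. The alkenylalanate is then trapped by formaldehyde at C10 with retention, so the trisubstituted allylic alcohol should form as the E isomer only.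

Step 11
Reactants: 16 (2E)-3-methyl-5-[(1S,3S,6S)-3-(TBSO)-2,2,6-trimethyl-6-(TESO)cyclohexyl]pent-2-en-1-ol
Product: 17 [(2R,3R)-3-methyl-3-{2-[(1S,3S,6S)-3-(TBSO)-2,2,6-trimethyl-6-(TESO)cyclohexyl]ethyl}oxiran-2-yl]methanol
Conditions: Ti(OiPr)4 (cat.), D-(−)-diisopropyl tartrate, t-BuOOH, 4 Å MS, CH2Cl2, −20 °C
Reagents that add atoms: tert-butyl hydroperoxide, CC(C)(C)OO
Why: Sharpless asymmetric epoxidation: the titanium D-(−)-tartrate catalyst epoxidises E-allylic alcohols of this substitution pattern to the (2R,3R)-epoxy alcohols, which sets C9 as (R). Control is by the reagent, the ring stereocentres being remote.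

Step 12
Reactants: 17 [(2R,3R)-3-methyl-3-{2-[(1S,3S,6S)-3-(TBSO)-2,2,6-trimethyl-6-(TESO)cyclohexyl]ethyl}oxiran-2-yl]methanol
Product: 18 (3R)-3-methyl-5-[(1S,3S,6S)-3-(TBSO)-2,2,6-trimethyl-6-(TESO)cyclohexyl]pentane-1,3-diol
Conditions: Red-Al [NaAlH2(OCH2CH2OCH3)2], THF, 0 °C → rt
Reagents that add atoms: none
Why: Alkoxide-directed hydride delivery from the aluminate bound to the C11 oxygen opens the epoxide at C10 (C2 of the epoxy alcohol), giving the 1,3-diol and leaving the C9–O bond and its configuration untouched.

Step 13
Reactants: 18 (3R)-3-methyl-5-[(1S,3S,6S)-3-(TBSO)-2,2,6-trimethyl-6-(TESO)cyclohexyl]pentane-1,3-diol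
Product: 19 (3R)-5-[(1S,3S,6S)-3,6-dihydroxy-2,2,6-trimethylcyclohexyl]-3-methylpentane-1,3-diol
Conditions: Bu4NF, THF, 60 °C
Reagents that add atoms: none
Why: Fluoride-induced desilylation removes both silyl ethers; it is placed before the coumarin is attached, so the forcing conditions needed for the neopentyl TBS ether meet no base-sensitive lactone.

Step 14
Reactants: 19 (3R)-5-[(1S,3S,6S)-3,6-dihydroxy-2,2,6-trimethylcyclohexyl]-3-methylpentane-1,3-diol; 20 umbelliferone (7-hydroxy-2H-chromen-2-one)
Product: 21 7-{[(3R)-5-[(1S,3S,6S)-3,6-dihydroxy-2,2,6-trimethylcyclohexyl]-3-hydroxy-3-methylpentyl]oxy}-2H-chromen-2-one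
Conditions: PPh3, DIAD, THF, 0 °C → rt
Reagents that add atoms: none
Why: Mitsunobu etherification: only the primary C11 hydroxyl forms a reactive alkoxyphosphonium, the neopentyl secondary and the two tertiary hydroxyls being too hindered. The acidic phenol of 20 displaces it by SN2 at a CH2 group, so no stereocentre is involved.

Step 15
Reactants: 21 7-{[(3R)-5-[(1S,3S,6S)-3,6-dihydroxy-2,2,6-trimethylcyclohexyl]-3-hydroxy-3-methylpentyl]oxy}-2H-chromen-2-one
Product: 22 7-{[(3R)-3-hydroxy-5-[(1S,6S)-6-hydroxy-2,2,6-trimethyl-3-oxocyclohexyl]-3-methylpentyl]oxy}-2H-chromen-2-one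
Conditions: Dess–Martin periodinane, NaHCO3, CH2Cl2, rt
Reagents that add atoms: none
Why: Dess–Martin oxidation of the single secondary alcohol gives the C2 ketone; tertiary alcohols, the aryl ether and the coumarin are inert, and no stereocentre is α to the new ketone.

## Compound list

1 | 4-methylpent-4-enal | CC(=C)CCC=O | starting material
2 | 3-methylbuta-1,2-diene | CC(C)=C=C | starting material
3 | (3-methylbut-2-en-1-yl)bis(isopinocampheyl)borane, Ipc groups of the (−)-α-pinene series | CC(C)=CCB([C@H]1C[C@H]2C[C@@H]([C@@H]1C)C2(C)C)[C@H]1C[C@H]2C[C@@H]([C@@H]1C)C2(C)C | intermediate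
4 | (4S)-3,3,7-trimethylocta-1,7-dien-4-yl bis(isopinocampheyl)borinate | C=CC(C)(C)[C@@H](OB([C@H]1C[C@H]2C[C@@H]([C@@H]1C)C2(C)C)[C@H]1C[C@H]2C[C@@H]([C@@H]1C)C2(C)C)CCC(C)=C | intermediate
5 | (4S)-3,3,7-trimethylocta-1,7-dien-4-ol | C=CC(C)(C)[C@@H](O)CCC(C)=C | intermediate
6 | tert-butyl(dimethyl){[(4S)-3,3,7-trimethylocta-1,7-dien-4-yl]oxy}silane | C=CC(C)(C)[C@@H](O[Si](C)(C)C(C)(C)C)CCC(C)=C | intermediate
7 | bis-ozonide of 6 (each alkene as a 1,2,4-trioxolane, silyloxy carbon S) | CC(C)(C1OCOO1)[C@@H](O[Si](C)(C)C(C)(C)C)CCC1(C)OCOO1 | intermediate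
8 | (3S)-3-[(tert-butyldimethylsilyl)oxy]-2,2-dimethyl-6-oxoheptanal | O=CC(C)(C)[C@@H](O[Si](C)(C)C(C)(C)C)CCC(C)=O | intermediate
9 | methyl (2E,5S)-5-[(tert-butyldimethylsilyl)oxy]-4,4-dimethyl-8-oxonon-2-enoate | CC(C)(/C=C/C(=O)OC)[C@@H](O[Si](C)(C)C(C)(C)C)CCC(C)=O | intermediate
10 | methyl 2-[(1S,3S,6S)-3-[(tert-butyldimethylsilyl)oxy]-6-hydroxy-2,2,6-trimethylcyclohexyl]acetate | CC1(C)[C@@H](O[Si](C)(C)C(C)(C)C)CC[C@](C)(O)[C@H]1CC(=O)OC | intermediate
11 | methyl 2-[(1S,3S,6S)-3-[(tert-butyldimethylsilyl)oxy]-2,2,6-trimethyl-6-[(triethylsilyl)oxy]cyclohexyl]acetate | CC1(C)[C@@H](O[Si](C)(C)C(C)(C)C)CC[C@](C)(O[Si](CC)(CC)CC)[C@H]1CC(=O)OC | intermediate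
12 | 2-[(1S,3S,6S)-3-[(tert-butyldimethylsilyl)oxy]-2,2,6-trimethyl-6-[(triethylsilyl)oxy]cyclohexyl]ethan-1-ol | CC1(C)[C@@H](O[Si](C)(C)C(C)(C)C)CC[C@](C)(O[Si](CC)(CC)CC)[C@H]1CCO | intermediate
13 | 1-iodo-2-[(1S,3S,6S)-3-[(tert-butyldimethylsilyl)oxy]-2,2,6-trimethyl-6-[(triethylsilyl)oxy]cyclohexyl]ethane | CC1(C)[C@@H](O[Si](C)(C)C(C)(C)C)CC[C@](C)(O[Si](CC)(CC)CC)[C@H]1CCI | intermediate
14 | 4-[(1S,3S,6S)-3-[(tert-butyldimethylsilyl)oxy]-2,2,6-trimethyl-6-[(triethylsilyl)oxy]cyclohexyl]but-1-yne | CC1(C)[C@@H](O[Si](C)(C)C(C)(C)C)CC[C@](C)(O[Si](CC)(CC)CC)[C@H]1CCC#C | intermediate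
15 | dimethyl{(1E)-2-methyl-4-[(1S,3S,6S)-3-[(tert-butyldimethylsilyl)oxy]-2,2,6-trimethyl-6-[(triethylsilyl)oxy]cyclohexyl]but-1-en-1-yl}alane | CC1(C)[C@@H](O[Si](C)(C)C(C)(C)C)CC[C@](C)(O[Si](CC)(CC)CC)[C@H]1CC/C(C)=C/[Al](C)C | intermediate
16 | (2E)-3-methyl-5-[(1S,3S,6S)-3-[(tert-butyldimethylsilyl)oxy]-2,2,6-trimethyl-6-[(triethylsilyl)oxy]cyclohexyl]pent-2-en-1-ol | CC1(C)[C@@H](O[Si](C)(C)C(C)(C)C)CC[C@](C)(O[Si](CC)(CC)CC)[C@H]1CC/C(C)=C/CO | intermediate
17 | [(2R,3R)-3-methyl-3-{2-[(1S,3S,6S)-3-[(tert-butyldimethylsilyl)oxy]-2,2,6-trimethyl-6-[(triethylsilyl)oxy]cyclohexyl]ethyl}oxiran-2-yl]methanol | CC1(C)[C@@H](O[Si](C)(C)C(C)(C)C)CC[C@](C)(O[Si](CC)(CC)CC)[C@H]1CC[C@@](C)(O2)[C@H]2CO | intermediate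
18 | (3R)-3-methyl-5-[(1S,3S,6S)-3-[(tert-butyldimethylsilyl)oxy]-2,2,6-trimethyl-6-[(triethylsilyl)oxy]cyclohexyl]pentane-1,3-diol | CC1(C)[C@@H](O[Si](C)(C)C(C)(C)C)CC[C@](C)(O[Si](CC)(CC)CC)[C@H]1CC[C@@](C)(O)CCO | intermediate
19 | (3R)-5-[(1S,3S,6S)-3,6-dihydroxy-2,2,6-trimethylcyclohexyl]-3-methylpentane-1,3-diol | CC1(C)[C@@H](O)CC[C@](C)(O)[C@H]1CC[C@@](C)(O)CCO | intermediate
20 | umbelliferone (7-hydroxy-2H-chromen-2-one) | Oc1ccc2ccc(=O)oc2c1 | starting material
21 | 7-{[(3R)-5-[(1S,3S,6S)-3,6-dihydroxy-2,2,6-trimethylcyclohexyl]-3-hydroxy-3-methylpentyl]oxy}-2H-chromen-2-one | CC1(C)[C@@H](O)CC[C@](C)(O)[C@H]1CC[C@@](C)(O)CCOc1ccc2ccc(=O)oc2c1 | intermediate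
22 | 7-{[(3R)-3-hydroxy-5-[(1S,6S)-6-hydroxy-2,2,6-trimethyl-3-oxocyclohexyl]-3-methylpentyl]oxy}-2H-chromen-2-one | CC1(C)C(=O)CC[C@](C)(O)[C@H]1CC[C@@](C)(O)CCOc1ccc2ccc(=O)oc2c1 | target

## Step count and least certain steps

Total step count: 15. Longest linear sequence: 15 steps (1 to 22); 2 and 20 enter as purchased materials.

**Step 5 (key step).**
- Most likely to go wrong: erosion of diastereoselectivity. This could come from closure through a samarium chelate between ketyl oxygen and ester carbonyl, or with the ketyl oxygen axial, both leading to the cis isomer and its lactone. It could also come from closure through the ring-flipped chair with the silyloxy group axial, which loses the 1,3-induction at C6. Conjugate reduction of the enoate before closure is a further risk. The cause is that the desired transition state places the C5 methyl syn-axial to a C1 methyl, so the energy gap to the competing geometries may be small.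
- Fallback: change the acceptor, setting out from 8. Olefination with diethyl cyanomethylphosphonate (LiCl, DBU, MeCN) would give the unsaturated nitrile F1, whose linear cyano group can neither chelate the ketyl samarium nor lactonise. The same SmI2 closure would give the hydroxy nitrile F2, and TESOTf with 2,6-lutidine the silyl ether F3. i-Bu2AlH at −78 °C with hydrolytic work-up would give the aldehyde F4, and NaBH4 in methanol would return the route at 12.

**Step 1.**
- Most likely to go wrong: incomplete enantiofacial discrimination, or sluggish transfer from the hindered prenylborane, because the reagent is bulky and must be made and used cold.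
- Fallback: from 1, Barbier reverse prenylation with prenyl bromide and indium powder in aqueous DMF would give the racemic alcohol F5. Dess–Martin oxidation would give the ketone F6, whose α-carbon is quaternary so the vinyl group cannot move into conjugation. Reduction with (−)-Ipc2BCl, the enantiomer that gives (S)-carbinols from tert-alkyl ketones, would rejoin the route at 5.

**Step 10.**
- Most likely to go wrong: incomplete regiocontrol of the methylalumination, or Lewis acid induced loss of the tertiary silyl ether under excess Me3Al.
- Fallback: from 14, Markovnikov hydration with (Ph3P)AuNTf2 (cat.) in aqueous dioxane would give the methyl ketone F7. Horner–Wadsworth–Emmons olefination with triethyl phosphonoacetate and NaH would give the E-enoate F8, the minor Z isomer being removed by chromatography. i-Bu2AlH would then reduce F8 to 16.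

**Step 13.**
- Most likely to go wrong: incomplete cleavage of the neopentyl TBS ether, because the C2 oxygen is shielded by the gem-dimethyl group, with decomposition on forcing.
- Fallback: reverse the order, from 18. Mitsunobu coupling with 20 (PPh3, DIAD) would give the bis-silyl aryl ether F9, and HF·pyridine in THF would remove both silyl groups under non-basic conditions to rejoin the route at 21.

**Step 14.**
- Most likely to go wrong: loss of chemoselectivity through intramolecular etherification of the activated C11 position by the C9 hydroxyl, or through cyclic phosphorane formation by the 1,3-diol.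
- Fallback: from 19, selective sulfonylation of the primary hydroxyl (TsCl, Et3N, Bu2SnO cat.) would give the tosylate F10. Williamson etherification with 20 and K2CO3 in DMF would give 21.

## Further compounds

F1 | step 5 | (2E,5S)-5-[(tert-butyldimethylsilyl)oxy]-4,4-dimethyl-8-oxonon-2-enenitrile | CC(C)(/C=C/C#N)[C@@H](O[Si](C)(C)C(C)(C)C)CCC(C)=O
F2 | step 5 | 2-[(1S,3S,6S)-3-[(tert-butyldimethylsilyl)oxy]-6-hydroxy-2,2,6-trimethylcyclohexyl]acetonitrile | CC1(C)[C@@H](O[Si](C)(C)C(C)(C)C)CC[C@](C)(O)[C@H]1CC#N
F3 | step 5 | 2-[(1S,3S,6S)-3-[(tert-butyldimethylsilyl)oxy]-2,2,6-trimethyl-6-[(triethylsilyl)oxy]cyclohexyl]acetonitrile | CC1(C)[C@@H](O[Si](C)(C)C(C)(C)C)CC[C@](C)(O[Si](CC)(CC)CC)[C@H]1CC#N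
F4 | step 5 | 2-[(1S,3S,6S)-3-[(tert-butyldimethylsilyl)oxy]-2,2,6-trimethyl-6-[(triethylsilyl)oxy]cyclohexyl]acetaldehyde | CC1(C)[C@@H](O[Si](C)(C)C(C)(C)C)CC[C@](C)(O[Si](CC)(CC)CC)[C@H]1CC=O
F5 | step 1 | racemic 3,3,7-trimethylocta-1,7-dien-4-ol | C=CC(C)(C)C(O)CCC(C)=C
F6 | step 1 | 3,3,7-trimethylocta-1,7-dien-4-one | C=CC(C)(C)C(=O)CCC(C)=C
F7 | step 10 | 4-[(1S,3S,6S)-3-[(tert-butyldimethylsilyl)oxy]-2,2,6-trimethyl-6-[(triethylsilyl)oxy]cyclohexyl]butan-2-one | CC1(C)[C@@H](O[Si](C)(C)C(C)(C)C)CC[C@](C)(O[Si](CC)(CC)CC)[C@H]1CCC(C)=O
F8 | step 10 | ethyl (2E)-3-methyl-5-[(1S,3S,6S)-3-[(tert-butyldimethylsilyl)oxy]-2,2,6-trimethyl-6-[(triethylsilyl)oxy]cyclohexyl]pent-2-enoate | CC1(C)[C@@H](O[Si](C)(C)C(C)(C)C)CC[C@](C)(O[Si](CC)(CC)CC)[C@H]1CC/C(C)=C/C(=O)OCC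
F9 | step 13 | 7-{[(3R)-3-hydroxy-3-methyl-5-[(1S,3S,6S)-3-[(tert-butyldimethylsilyl)oxy]-2,2,6-trimethyl-6-[(triethylsilyl)oxy]cyclohexyl]pentyl]oxy}-2H-chromen-2-one | CC1(C)[C@@H](O[Si](C)(C)C(C)(C)C)CC[C@](C)(O[Si](CC)(CC)CC)[C@H]1CC[C@@](C)(O)CCOc1ccc2ccc(=O)oc2c1
F10 | step 14 | (3R)-5-[(1S,3S,6S)-3,6-dihydroxy-2,2,6-trimethylcyclohexyl]-3-hydroxy-3-methylpentyl 4-methylbenzenesulfonate | CC1(C)[C@@H](O)CC[C@](C)(O)[C@H]1CC[C@@](C)(O)CCOS(=O)(=O)c1ccc(C)cc1
A1 | alternative 1 | 2-methyl-2-[2-(2,6,6-trimethylcyclohexa-2,4-dien-1-yl)ethyl]-1,3-dioxolane, ring methine configured as C6 of the target | CC1(C)C=CC=C(C)[C@H]1CCC2(C)OCCO2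
A2 | alternative 1 | 4-hydroxy-4,6,6-trimethyl-5-[2-(2-methyl-1,3-dioxolan-2-yl)ethyl]cyclohex-2-en-1-one, hydroxyl trans to the side chain | CC1(C)C(=O)C=C[C@](C)(O)[C@H]1CCC2(C)OCCO2
A3 | alternative 2 | (1S,2S,4S)-type ring bromoacetate: 4-[(tert-butyldimethylsilyl)oxy]-1,3,3-trimethyl-2-(3-oxobutyl)cyclohexyl 2-bromoacetate, configured as 10 | CC1(C)[C@@H](O[Si](C)(C)C(C)(C)C)CC[C@](C)(OC(=O)CBr)[C@H]1CCC(C)=O
A4 | alternative 2 | eight-membered hydroxy lactone fused to the ring at C5 and C6, C9 configured as in the target | CC1(C)[C@@H](O[Si](C)(C)C(C)(C)C)CC[C@](C)(O2)[C@H]1CC[C@@](C)(O)CC2=O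
A5 | alternative 3 | 4-[(tert-butyldimethylsilyl)oxy]-4-methylcyclohexa-2,5-dien-1-one | CC1(O[Si](C)(C)C(C)(C)C)C=CC(=O)C=C1
A6 | alternative 3 | {(3S)-type chain Grignard reagent} [3-methyl-3-[(triethylsilyl)oxy]-5-[(triisopropylsilyl)oxy]pentyl]magnesium bromide, C9 configured as in the target | Br[Mg]CC[C@@](C)(O[Si](CC)(CC)CC)CCO[Si](C(C)C)(C(C)C)C(C)C
A7 | alternative 3 | 5-alkyl-4,6-dimethyl-4-[(tert-butyldimethylsilyl)oxy]cyclohex-2-en-1-one carrying the bis-silylated C7–C11 chain | C[C@@H]1C(=O)C=C[C@](C)(O[Si](C)(C)C(C)(C)C)[C@H]1CC[C@@](C)(O[Si](CC)(CC)CC)CCO[Si](C(C)C)(C(C)C)C(C)C
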